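A direct plan would build the ring A ketone by aryl-metal chemistry and close ring C last at O1–C8a. It would metalate 1-bromo-2-fluoro-4-methoxybenzene A1 between F and OMe and prenylate it to A2, convert A2 by halogen–magnesium exchange and acylation into the 2-fluoroacetophenone A3, join A3 with 1-bromo-2,4,5-trimethoxybenzene A4 by palladium-catalysed α-arylation to the deoxybenzoin A5, then C-formylate A5 to the formyl enolate A6 and displace fluoride with its oxygen to reach the target.
Weak point 1, the fluoride-displacing ring closure: it would be an untested SNAr placed last, at a C–F bond flanked by the prenyl group, on a ring whose only activator (the ketone) is by then part of the delocalised anion A6; deformylation would be the easy escape.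
Weak point 2, the α-arylation of A3 with A4: an electron-rich, ortho-substituted bromide adds slowly to zerovalent palladium, the methyl ketone can arylate twice, and the ortho-fluoro ketone and the prenyl alkene would sit in a hot basic palladium mixture.
Weak point 3, the cryogenic prenylation of A1 to A2: the ortho-fluoro aryllithium can lose LiF to an aryne or scramble bromine, uncatalysed allylation mixes SN2 and SN2′ products, and the fluorine is carried through the whole plan only to be expelled.

Retrosynthetic overview of the new route
- Ring C is cut at O1–C2 and C3–C4, and the prenyl group at C8–C1''. All three bonds form in the last step from a chalcone epoxide whose C5 unit still sits on O1 as a 1,1-dimethylallyl ether.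
- The C3–C1' bond to ring B is never made: it is the aryl–CHO bond of commercial 2,4,5-trimethoxybenzaldehyde. The 2- and 4-methoxy groups of ring B (ortho and para to C1') stabilise a benzylic cation at the future C3 and so direct a 1,2-shift of the ring A aroyl group onto that carbon, which turns the chalcone skeleton into the isoflavone skeleton.
- The prenyl group at C8 lies between O1 and the C7 methoxy group. It is delivered from O1 by aromatic Claisen rearrangement, which has only C8 as a free ortho position (C4a carries the carbonyl) and which frees O1 to close ring C on the formyl carbon.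
- Rings A and B are bought; ring C is the only ring formed and closes last. The design needs no aryl halide, no aryl-metal species, no α-arylation and no SNAr.

Key step: step 5

Remark on the chemistry: epoxide 9 and the intermediates 10 to 12 are racemates or tautomer mixtures; this has no consequence because the target is achiral.

Step 1
Reactants: 1 2-methylbut-3-en-2-ol; 2 di-tert-butyl dicarbonate (Boc2O)
Product: 4 tert-butyl (2-methylbut-3-en-2-yl) carbonate, via lithium 2-methylbut-3-en-2-olate 3 (not isolated)
Conditions: n-BuLi (1.05 equiv), THF, 0 °C, 30 min; Boc2O (1.1 equiv), 0 °C → rt; H2O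
Reagents that add atoms: none
Why: O-acylation of the lithium alkoxide of a tertiary allylic alcohol by Boc2O is the standard preparation of tertiary allyl tert-butyl carbonates, and the tert-butyl carbonate anion that is released does not react further.

Step 2
Reactants: 5 1-(2-hydroxy-4-methoxyphenyl)ethan-1-one (paeonol); 4 tert-butyl (2-methylbut-3-en-2-yl) carbonate
Product: 6 1-[4-methoxy-2-(2-methylbut-3-en-2-yloxy)phenyl]ethan-1-one
Conditions: 4 (1.5 equiv), Pd(PPh3)4 (3 mol%), 4 Å MS, THF, 0 °C, 2 h
Reagents that add atoms: none
Why: In this Tsuji–Trost decarboxylative O-allylation, zerovalent palladium ionises 4 to the (1,1-dimethylallyl)palladium cation, CO2 and tert-butoxide, which deprotonates the chelated phenol, and at 0 °C the phenoxide should attack the more substituted allyl terminus (kinetic control) to give the tertiary ether, as in known reverse O-prenylations of phenols.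

Step 3
Reactants: 6 1-[4-methoxy-2-(2-methylbut-3-en-2-yloxy)phenyl]ethan-1-one; 7 2,4,5-trimethoxybenzaldehyde
Product: 8 (E)-1-[4-methoxy-2-(2-methylbut-3-en-2-yloxy)phenyl]-3-(2,4,5-trimethoxyphenyl)prop-2-en-1-one
Conditions: 7 (1.05 equiv), KOH (3 equiv), EtOH, rt, 36 h
Reagents that add atoms: none
Why: In this Claisen–Schmidt condensation the methyl ketone enolate adds to the non-enolisable aldehyde and the aldol dehydrates to the conjugated E-enone, while the tertiary allyl aryl ether is inert to hydroxide at room temperature.

Step 4
Reactants: 8 (E)-1-[4-methoxy-2-(2-methylbut-3-en-2-yloxy)phenyl]-3-(2,4,5-trimethoxyphenyl)prop-2-en-1-one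
Product: 9 rac-[4-methoxy-2-(2-methylbut-3-en-2-yloxy)phenyl][(2R,3S)-3-(2,4,5-trimethoxyphenyl)oxiran-2-yl]methanone (trans epoxide)
Conditions: 30% aq H2O2 (5 equiv), 2 M aq NaOH (1.5 equiv), MeOH/THF 1:1, 0 °C → rt; aq NaHCO3 work-up; Et3N-deactivated silica
Reagents that add atoms: hydrogen peroxide, OO
Why: In this Weitz–Scheffer epoxidation the hydroperoxide anion adds in conjugate fashion to the enone and the enolate closes with loss of hydroxide, which should give the racemic trans epoxide (both stereocentres follow from the E geometry and are erased in step 5) and leave the isolated vinyl group untouched, because HOO− attacks only electron-poor alkenes.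

Step 5
Reactants: 9 rac-[4-methoxy-2-(2-methylbut-3-en-2-yloxy)phenyl][(2R,3S)-3-(2,4,5-trimethoxyphenyl)oxiran-2-yl]methanone
Product: 13 prebarbigerone [7-methoxy-8-(3-methylbut-2-en-1-yl)-3-(2,4,5-trimethoxyphenyl)-4H-chromen-4-one], via keto aldehyde enol 10 (not isolated), via prenylphenol 11 (not isolated), via 2-hydroxyisoflavanone 12 (not isolated)
Conditions: BF3·OEt2 (0.3 equiv), CH2Cl2, −78 °C, 30 min; Et3N (0.5 equiv); evaporate; degassed o-xylene, 135 °C, 3 h; then PPTS (10 mol%), 80 °C, 1 h
Reagents that add atoms: none
Why: The Lewis acid opens the epoxide at the benzylic carbon (the future C3), where the ortho and para methoxy groups of ring B stabilise the cation, and the ring A aroyl group migrates to it from the neighbouring carbon (House–Meinwald 1,2-acyl shift), which forms the C3–C4 bond and turns the former α-carbon into the formyl carbon C2 of the enolised β-keto aldehyde 10; the closest known reaction is the BF3-mediated rearrangement of 2'-alkoxychalcone epoxides to α-formyldeoxybenzoins, a known entry to isoflavones. Heating then drives the aromatic Claisen rearrangement of the aryl 1,1-dimethylallyl ether, a [3,3] shift that moves the C5 unit from O1 to C8 as a normal prenyl group and, after enolisation of the dienone, gives the free phenol 11 (closest known reaction: Claisen rearrangement of aryl 1,1-dimethylallyl ethers to ortho-prenylphenols). Ring C closes at the heteroatom by 6-exo-trig addition of O1 to the formyl carbon to give the hemiacetal 12, and loss of water, helped by PPTS, should give the aromatic 4-pyranone. The step needs three selectivities: acyl rather than hydride migration, secured by the high migratory aptitude of the acyl group in chalcone epoxides and by the stabilised cation; survival of the tertiary allyl ether in the first stage, secured by the much faster ionisation of the trimethoxyphenyl epoxide at −78 °C with a substoichiometric amount of BF3·OEt2; and Claisen delivery to C8 only, secured because the other ortho position of O1 (C4a) carries the carbonyl group. No stereocentre remains: the two stereocentres of 9 and those of 12 are lost, and the target is achiral.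

Compound list
1 | 2-methylbut-3-en-2-ol | CC(C)(O)C=C | starting material
2 | di-tert-butyl dicarbonate | CC(C)(C)OC(=O)OC(=O)OC(C)(C)C | starting material
3 | lithium 2-methylbut-3-en-2-olate | [Li+].[O-]C(C)(C)C=C | intermediate
4 | tert-butyl (2-methylbut-3-en-2-yl) carbonate | CC(C)(C)OC(=O)OC(C)(C)C=C | intermediate
5 | 1-(2-hydroxy-4-methoxyphenyl)ethan-1-one (paeonol) | CC(=O)c1ccc(OC)cc1O | starting material
6 | 1-[4-methoxy-2-(2-methylbut-3-en-2-yloxy)phenyl]ethan-1-one | CC(=O)c1ccc(OC)cc1OC(C)(C)C=C | intermediate
7 | 2,4,5-trimethoxybenzaldehyde | COc1cc(OC)c(C=O)cc1OC | starting material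
8 | (E)-1-[4-methoxy-2-(2-methylbut-3-en-2-yloxy)phenyl]-3-(2,4,5-trimethoxyphenyl)prop-2-en-1-one | COc1ccc(C(=O)/C=C/c2cc(OC)c(OC)cc2OC)c(OC(C)(C)C=C)c1 | intermediate
9 | rac-[4-methoxy-2-(2-methylbut-3-en-2-yloxy)phenyl][(2R,3S)-3-(2,4,5-trimethoxyphenyl)oxiran-2-yl]methanone (trans, racemic, one enantiomer drawn) | COc1ccc(C(=O)[C@@H]2O[C@H]2c3cc(OC)c(OC)cc3OC)c(OC(C)(C)C=C)c1 | intermediate
10 | (Z)-3-hydroxy-1-[4-methoxy-2-(2-methylbut-3-en-2-yloxy)phenyl]-2-(2,4,5-trimethoxyphenyl)prop-2-en-1-one (enol form of the 3-oxopropanal) | O/C=C(/c1cc(OC)c(OC)cc1OC)C(=O)c1ccc(OC)cc1OC(C)(C)C=C | intermediate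
11 | (Z)-3-hydroxy-1-[2-hydroxy-4-methoxy-3-(3-methylbut-2-en-1-yl)phenyl]-2-(2,4,5-trimethoxyphenyl)prop-2-en-1-one | O/C=C(/c1cc(OC)c(OC)cc1OC)C(=O)c1ccc(OC)c(CC=C(C)C)c1O | intermediate
12 | 2-hydroxy-7-methoxy-8-(3-methylbut-2-en-1-yl)-3-(2,4,5-trimethoxyphenyl)chroman-4-one (racemic, mixture of diastereomers) | COc1cc(OC)c(C2C(O)Oc3c(CC=C(C)C)c(OC)ccc3C2=O)cc1OC | intermediate
13 | prebarbigerone, 7-methoxy-8-(3-methylbut-2-en-1-yl)-3-(2,4,5-trimethoxyphenyl)-4H-chromen-4-one (achiral) | COc1cc(OC)c(-c2coc3c(CC=C(C)C)c(OC)ccc3c2=O)cc1OC | target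

Total step count: 5. Longest linear sequence: 5 steps (1 → 4 → 6 → 8 → 9 → 13); paeonol 5 enters in step 2 and aldehyde 7 in step 3.

Steps most likely to fail

Step 5. What may go wrong: in the Lewis acid stage the O1 ether oxygen may take part at the benzylic cation, or the tertiary allyl ether may ionise, so that the C5 unit is lost or the ring closes toward the 2-aryl skeleton. In the thermal stage the β-keto aldehyde may deformylate, or the ether may lose isoprene before it rearranges. The fallback builds ring C first and attaches ring B by cross-coupling. It sets out from ketone 6, which would be heated in toluene at 110 °C (aromatic Claisen rearrangement) to give 1-[2-hydroxy-4-methoxy-3-(3-methylbut-2-en-1-yl)phenyl]ethan-1-one F1. Condensation with N,N-dimethylformamide dimethyl acetal at 90 °C would give (E)-3-(dimethylamino)-1-[2-hydroxy-4-methoxy-3-(3-methylbut-2-en-1-yl)phenyl]prop-2-en-1-one F2. Iodine (1.05 equiv) and pyridine in CHCl3 at 0 °C would close ring C to 3-iodo-7-methoxy-8-(3-methylbut-2-en-1-yl)-4H-chromen-4-one F3; the small excess of iodine is meant to spare the prenyl alkene. Suzuki–Miyaura coupling of the iodide with commercial (2,4,5-trimethoxyphenyl)boronic acid (Pd(dppf)Cl2, Na2CO3, dioxane/H2O, 80 °C) would come back to the route at the target 13.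

Step 2. What may go wrong: the phenoxide may attack the unsubstituted allyl terminus, or zerovalent palladium may re-ionise the product, so that the linear prenyl ether forms; the hydrogen-bonded phenol may also react slowly. The fallback makes the tertiary ether through an alkyne. It sets out from phenol 5, which would be alkylated with 3-chloro-3-methylbut-1-yne (CuCl2·2H2O 1 mol%, DBU, MeCN, 0 °C) to give 1-[4-methoxy-2-(2-methylbut-3-yn-2-yloxy)phenyl]ethan-1-one F4. Semi-hydrogenation (H2 1 atm, Pd/CaCO3 poisoned with Pb(OAc)2, quinoline, EtOAc) would come back to the route at ether 6.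

Step 4. What may go wrong: hydroperoxide may add only slowly to the doubly donor-substituted enone, and the acid-labile epoxide may open during isolation. The fallback forms the epoxide by C–C bond formation, without the chalcone 8. It sets out from ketone 6, whose lithium enolate (LiN(SiMe3)2, THF, −78 °C) would be chlorinated with TsCl to give 2-chloro-1-[4-methoxy-2-(2-methylbut-3-en-2-yloxy)phenyl]ethan-1-one F5. Darzens condensation with aldehyde 7 (KOtBu, THF/t-BuOH, −20 → 0 °C) would come back to the route at the trans epoxide 9, which would be used crude.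

Further compounds
F1 | step 5 | 1-[2-hydroxy-4-methoxy-3-(3-methylbut-2-en-1-yl)phenyl]ethan-1-one | CC(=O)c1ccc(OC)c(CC=C(C)C)c1O
F2 | step 5 | (E)-3-(dimethylamino)-1-[2-hydroxy-4-methoxy-3-(3-methylbut-2-en-1-yl)phenyl]prop-2-en-1-one | CN(C)/C=C/C(=O)c1ccc(OC)c(CC=C(C)C)c1O
F3 | step 5 | 3-iodo-7-methoxy-8-(3-methylbut-2-en-1-yl)-4H-chromen-4-one | COc1ccc2c(occ(I)c2=O)c1CC=C(C)C
F4 | step 2 | 1-[4-methoxy-2-(2-methylbut-3-yn-2-yloxy)phenyl]ethan-1-one | CC(=O)c1ccc(OC)cc1OC(C)(C)C#C
F5 | step 4 | 2-chloro-1-[4-methoxy-2-(2-methylbut-3-en-2-yloxy)phenyl]ethan-1-one | ClCC(=O)c1ccc(OC)cc1OC(C)(C)C=C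
A1 | direct plan | 1-bromo-2-fluoro-4-methoxybenzene | COc1ccc(Br)c(F)c1
A2 | direct plan | 1-bromo-2-fluoro-4-methoxy-3-(3-methylbut-2-en-1-yl)benzene | COc1ccc(Br)c(F)c1CC=C(C)C
A3 | direct plan | 1-[2-fluoro-4-methoxy-3-(3-methylbut-2-en-1-yl)phenyl]ethan-1-one | COc1ccc(C(C)=O)c(F)c1CC=C(C)C
A4 | direct plan | 1-bromo-2,4,5-trimethoxybenzene | COc1cc(OC)c(Br)cc1OC
A5 | direct plan | 1-[2-fluoro-4-methoxy-3-(3-methylbut-2-en-1-yl)phenyl]-2-(2,4,5-trimethoxyphenyl)ethan-1-one | COc1ccc(C(=O)Cc2cc(OC)c(OC)cc2OC)c(F)c1CC=C(C)C
A6 | direct plan | potassium (Z)-3-[2-fluoro-4-methoxy-3-(3-methylbut-2-en-1-yl)phenyl]-3-oxo-2-(2,4,5-trimethoxyphenyl)prop-1-en-1-olate | [K+].[O-]/C=C(/c1cc(OC)c(OC)cc1OC)C(=O)c1ccc(OC)c(CC=C(C)C)c1F
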